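**Retrosynthetic overview** (labdane numbering: ring A = C1–C5, C10; ring B = C5–C10; C17 = exocyclic CH2 on C8; C18 = CH2O on C4; C11–C16 = side chain)
1. Last bonds: the C18–O ester (acid chloride of 4-acetoxycinnamic acid) and C12–C13 (C12 Grignard reagent opening (S)-β-butyrolactone with inversion, which sets C13); C15 is carried as an allyl ester.
2. The C8=C17 methylene is the Ramberg–Bäcklund product of a C8 methyl sulfone (the S-methyl carbon becomes C17).
3. Ring B is closed by a radical [4+2] annulation that forms C6–C7 and C8–C9 in one operation from a ring-A iodide/enoate and methyl vinyl sulfone. The enabling feature: C6 and C9 are trans-diequatorial arms on the adjacent ring-A carbons C5 and C10, and C8 carries the one-carbon branch C17, so C7–C8(–S–C17) maps onto the vinyl sulfone inserted between a C6 radical and a C9=C11 enoate.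
4. The C4/C5/C10 triad of ring A comes from a temporary 3-oxabicyclo[3.3.1]nonane lactone (C18–O–C9(=O) bridge): auxiliary-controlled methylation sets C10, a stereoconvergent aldol–lactonisation with formaldehyde sets C4, and hydroboration from the lactone face sets C5.
5. Ring order: ring A (bought as a cyclohexanone) → temporary lactone ring (closed in step 4, opened in step 9) → ring B (step 11).

Key step: step 11

Assumption: the lithio-enamine from tert-butyl L-valinate is taken to be methylated on the face that gives the (1R)-ester under the conditions of step 2; if the sense is the opposite, tert-butyl D-valinate is used in the same way.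
Note: some ring descriptors change between intermediates only because CIP priorities change; the SMILES strings are authoritative.

**Step 1**
Reactants: 1 methyl 2-oxocyclohexane-1-carboxylate; 2 tert-butyl L-valinate
Product: 3 methyl 2-{[(2S)-1-tert-butoxy-3-methyl-1-oxobutan-2-yl]amino}cyclohex-1-ene-1-carboxylate
Conditions: BF3·OEt2 (cat.), benzene, reflux, azeotropic removal of water
Reagents that add atoms: none
Why: Acid-catalysed condensation of the β-keto ester with the primary amine should give the conjugated, hydrogen-bonded enamino ester (enamine formation; no new stereocentre).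

**Step 2**
Reactants: 3 enamino ester
Product: 5 methyl (1R)-1-methyl-2-oxocyclohexane-1-carboxylate, via methylated imine 4 (not isolated)
Conditions: LiN(i-Pr)2, toluene, −78 °C; HMPA, MeI, −78 → −55 °C; then 10% aq. citric acid, THF, 23 °C
Reagents that add atoms: iodomethane CI; water O
Why: Auxiliary-controlled α-alkylation of a β-keto ester enamine: the chelated lithio-enamine is shielded on one face by the valine tert-butyl ester, so MeI should enter from the other and set the quaternary C10 centre, and hydrolysis of imine 4 returns the ketone and the auxiliary.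

**Step 3**
Reactants: 5 methyl (1R)-1-methyl-2-oxocyclohexane-1-carboxylate
Product: 6 methyl (1R,3RS)-1,3-dimethyl-2-oxocyclohexane-1-carboxylate
Conditions: LiN(i-Pr)2, THF, −78 °C; MeI, −78 → 0 °C
Reagents that add atoms: iodomethane CI
Why: Kinetic ketone enolate alkylation is regiospecific because C3 is the only enolisable position, and the new tertiary centre may form as a mixture since the next step passes through its enolate.

**Step 4**
Reactants: 6 methyl (1R,3RS)-1,3-dimethyl-2-oxocyclohexane-1-carboxylate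
Product: 8 (1R,5R)-1,5-dimethyl-3-oxabicyclo[3.3.1]nonane-2,9-dione, via cis-hydroxy ester 7 (not isolated)
Conditions: LiN(i-Pr)2, THF, −78 → −20 °C; CH2O (gas), −78 → 23 °C; aq. NH4Cl
Reagents that add atoms: formaldehyde C=O
Why: Tandem aldol addition–lactonisation: the enolate adds formaldehyde reversibly on both faces, but only the aldolate with CH2O− cis to the C10 ester (7) can close the bridged δ-lactone with loss of methoxide, so retro-aldol equilibration should funnel the material to the cis-dimethyl lactone and the C4 quaternary centre is set by the C10 centre.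

**Step 5**
Reactants: 8 keto lactone
Product: 9 (1R,5S)-1,5-dimethyl-9-methylidene-3-oxabicyclo[3.3.1]nonan-2-one
Conditions: Zn, CH2Br2, TiCl4, THF/CH2Cl2, 0 → 23 °C
Reagents that add atoms: dibromomethane BrCBr
Why: Lombardo–Takai methylenation should convert the exposed bridging ketone into the methylidene under non-basic conditions that leave the lactone and the non-enolisable β-dicarbonyl array intact.

**Step 6**
Reactants: 9 methylidene lactone
Product: 11 (1R,5S,9R)-9-(hydroxymethyl)-1,5-dimethyl-3-oxabicyclo[3.3.1]nonan-2-one, via B-alkyl borane 10 (not isolated)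
Conditions: 9-BBN, THF, 60 °C; then 30% H2O2, aq. NaOAc, 0 → 23 °C
Reagents that add atoms: hydrogen peroxide OO
Why: Hydroboration–oxidation: the bulky borane should add anti-Markovnikov from the face over the lactone bridge, which presents a flat carbonyl carbon and an oxygen instead of the two axial C–H bonds of the carbocyclic bridge, so hydrogen is delivered to C5 cis to C9 and C18 and the oxidation retains configuration.

**Step 7**
Reactants: 11 hydroxy lactone
Product: 12 (1R,5S,9R)-9-(iodomethyl)-1,5-dimethyl-3-oxabicyclo[3.3.1]nonan-2-one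
Conditions: PPh3, I2, imidazole, CH2Cl2, 0 → 23 °C
Reagents that add atoms: iodine II
Why: Appel-type iodination of the primary alcohol through its alkoxyphosphonium salt touches no stereocentre and leaves the lactone alone.

**Step 8**
Reactants: 12 iodo lactone
Product: 13 (1R,2RS,5S,9R)-9-(iodomethyl)-1,5-dimethyl-3-oxabicyclo[3.3.1]nonan-2-ol
Conditions: i-Bu2AlH, CH2Cl2, −78 °C; aq. potassium sodium tartrate
Reagents that add atoms: none
Why: Partial reduction of the lactone stops at the stable bridged tetrahedral aluminate and gives the lactol, which keeps C9 at the aldehyde level and C18 at the alcohol level so the two arms stay differentiated.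

**Step 9**
Reactants: 13 lactol; 14 methyl (triphenyl-λ5-phosphanylidene)acetate
Product: 16 methyl (2E)-3-[(1S,2S,3S)-3-(hydroxymethyl)-2-(iodomethyl)-1,3-dimethylcyclohexyl]prop-2-enoate, via hydroxy aldehyde 15 (not isolated)
Conditions: PhCO2H (cat.), toluene, 90 °C
Reagents that add atoms: none
Why: Wittig olefination of the ring-opened hydroxy aldehyde with a stabilised ylide should give the (E)-enoate and free the C18 alcohol, the hindered primary iodide being a poor alkylating agent for the ylide.

**Step 10**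
Reactants: 16 hydroxy enoate
Product: 17 methyl (2E)-3-[(1S,2S,3S)-3-({[tert-butyl(dimethyl)silyl]oxy}methyl)-2-(iodomethyl)-1,3-dimethylcyclohexyl]prop-2-enoate
Conditions: TBSCl, imidazole, DMF, 23 °C
Reagents that add atoms: tert-butyl(chloro)dimethylsilane CC(C)(C)[Si](C)(C)Cl
Why: Silyl ether formation protects the neopentyl C18 alcohol for the radical and organometallic steps and removes the risk of oxa-Michael addition to the enoate.

**Step 11**
Reactants: 17 iodo enoate; 18 methyl vinyl sulfone
Product: 22 methyl 2-[(1S,2RS,4aS,5S,8aR)-5-({[tert-butyl(dimethyl)silyl]oxy}methyl)-2-methanesulfonyl-5,8a-dimethyldecahydronaphthalen-1-yl]acetate, via C6 radical 19 (not isolated), via C8 sulfonyl radical 20 (not isolated), via C11 ester radical 21 (not isolated)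
Conditions: (Me3Si)3SiH (1.3 equiv) and AIBN (0.2 equiv) added over 8 h to 17 and 18 (5 equiv), benzene (0.02 M), 80 °C
Reagents that add atoms: none
Why: The silyl radical abstracts iodine from 17 to give the nucleophilic primary C6 radical 19, which adds to the CH2 terminus (C7) of the electron-poor vinyl sulfone; the α-sulfonyl C8 radical 20 then attacks the enoate β-carbon C9, and the α-ester C11 radical 21 takes hydrogen from the silane, which carries the chain. The closest known reaction type is the silane- or stannane-mediated radical annulation, that is a Giese addition followed by exo cyclisation onto a tethered acrylate, as in tandem radical conjugate addition–cyclisations of bis-enoates. Ring B closes in the 6-exo-trig mode through a chair transition state in which the C5–C6 and C10–C9 bonds are both equatorial on ring A, so only the trans-fused decalin can form. C9 is set in that chair: the enoate arm should lie pseudo-equatorial to avoid the axial hydrogens at C5 and C7, which leaves H9 axial and anti to the axial C10 methyl, while the C8 epimers are of no consequence because C8 becomes sp2 in step 13. The step needs chemoselectivity along the chain: the C6 radical must take the vinyl sulfone (used in excess; its own enoate is only reachable by 4-exo or 5-endo closure), the C8 radical must cyclise before it is reduced (slow addition of silane, arms held gauche next to the quaternary C10, Thorpe–Ingold effect), and the chain must stop after one vinyl sulfone, which the electrophilic character of radicals 20 and 21 toward a second electron-poor alkene secures.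

**Step 12**
Reactants: 22 sulfonyl ester
Product: 23 2-[(1S,2RS,4aS,5S,8aR)-5-({[tert-butyl(dimethyl)silyl]oxy}methyl)-2-methanesulfonyl-5,8a-dimethyldecahydronaphthalen-1-yl]ethan-1-ol
Conditions: LiAlH4, THF, 0 °C
Reagents that add atoms: none
Why: Hydride reduction of the methyl ester gives the C12 alcohol while the dialkyl sulfone and the silyl ether are inert, which removes the enolisable ester before the base-mediated olefination.

**Step 13**
Reactants: 23 sulfonyl alcohol
Product: 26 2-[(1R,4aS,5S,8aS)-5-({[tert-butyl(dimethyl)silyl]oxy}methyl)-5,8a-dimethyl-2-methylidenedecahydronaphthalen-1-yl]ethan-1-ol, via bromomethyl sulfone 24 (not isolated), via episulfone 25 (not isolated)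
Conditions: KOH on Al2O3, BrCF2CF2Br, t-BuOH/CH2Cl2, 0 → 23 °C
Reagents that add atoms: none
Why: Ramberg–Bäcklund reaction with in situ halogenation: α-bromination of the sulfone by the bromofluorocarbon (which releases no carbene), 1,3-elimination to the episulfone and loss of SO2 should give an alkene that can only be the C8=C17 exocyclic methylene whichever α-carbon is halogenated, and the C8 stereocentre disappears.

**Step 14**
Reactants: 26 methylidene alcohol
Product: 27 (1R,4aS,5S,8aS)-1-(2-bromoethyl)-5-({[tert-butyl(dimethyl)silyl]oxy}methyl)-5,8a-dimethyl-2-methylidenedecahydronaphthalene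
Conditions: CBr4, PPh3, CH2Cl2, 0 °C
Reagents that add atoms: tetrabromomethane BrC(Br)(Br)Br
Why: Appel bromination of the unhindered primary alcohol runs under neutral conditions that leave the exocyclic alkene and the silyl ether untouched.

**Step 15**
Reactants: 27 bromide; 28 (S)-β-butyrolactone
Product: 30 (3S)-5-[(1R,4aS,5S,8aS)-5-({[tert-butyl(dimethyl)silyl]oxy}methyl)-5,8a-dimethyl-2-methylidenedecahydronaphthalen-1-yl]-3-methylpentanoic acid, via Grignard reagent 29 (not isolated)
Conditions: Mg, THF, 40 °C; then 28, CuBr·SMe2 (10 mol %), THF/Me2S, −30 → 0 °C; aq. HCl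
Reagents that add atoms: none
Why: Copper-catalysed SN2 opening of the β-lactone at its methyl-bearing β-carbon by the primary Grignard reagent (alkyl–oxygen cleavage) forms C12–C13 with inversion, so the (S)-lactone should give the (13S)-acid directly.

**Step 16**
Reactants: 30 acid
Product: 31 prop-2-en-1-yl (3S)-5-[(1R,4aS,5S,8aS)-5-({[tert-butyl(dimethyl)silyl]oxy}methyl)-5,8a-dimethyl-2-methylidenedecahydronaphthalen-1-yl]-3-methylpentanoate
Conditions: allyl bromide, Cs2CO3, DMF, 23 °C
Reagents that add atoms: allyl bromide C=CCBr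
Why: O-alkylation of the caesium carboxylate masks C15 as an allyl ester chemoselectively.

**Step 17**
Reactants: 31 allyl ester silyl ether
Product: 32 prop-2-en-1-yl (3S)-5-[(1R,4aS,5S,8aS)-5-(hydroxymethyl)-5,8a-dimethyl-2-methylidenedecahydronaphthalen-1-yl]-3-methylpentanoate
Conditions: Bu4NF, THF, 23 → 40 °C
Reagents that add atoms: none
Why: Fluoride-induced cleavage of the silyl ether liberates the C18 alcohol, the allyl ester and the alkene being stable to fluoride.

**Step 18**
Reactants: 32 alcohol; 33 (2E)-3-[4-(acetyloxy)phenyl]prop-2-enoic acid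
Product: 35 prop-2-en-1-yl (3S)-5-[(1R,4aS,5S,8aS)-5-({[(2E)-3-(4-acetoxyphenyl)prop-2-enoyl]oxy}methyl)-5,8a-dimethyl-2-methylidenedecahydronaphthalen-1-yl]-3-methylpentanoate, via acid chloride 34 (not isolated)
Conditions: 33, (COCl)2, DMF (cat.), CH2Cl2, 0 → 23 °C; then 32, pyridine, DMAP (cat.), CH2Cl2, 0 → 23 °C
Reagents that add atoms: none
Why: Nucleophile-catalysed acylation of the neopentyl alcohol by the acid chloride made in situ installs the (E)-cinnamate, the acid chloride being far more reactive than the aryl acetate so that acetyl transfer should not compete.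

**Step 19**
Reactants: 35 protected ester
Product: 36 (3S)-5-[(1R,4aS,5S,8aS)-5-({[(2E)-3-(4-hydroxyphenyl)prop-2-enoyl]oxy}methyl)-5,8a-dimethyl-2-methylidenedecahydronaphthalen-1-yl]-3-methylpentanoic acid
Conditions: Pd(PPh3)4 (5 mol %), morpholine (10 equiv), THF, 23 °C; aq. citric acid
Reagents that add atoms: none
Why: Tsuji–Trost deallylation by zerovalent palladium with morpholine as allyl acceptor frees the C15 acid, and the same amine should cleave the phenolic acetate by aminolysis, while the hindered conjugated alkyl cinnamate and the exocyclic alkene are untouched.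

**Compound list**
1 | methyl 2-oxocyclohexane-1-carboxylate | COC(=O)C1CCCCC1=O | starting material
2 | tert-butyl L-valinate | CC(C)[C@H](N)C(=O)OC(C)(C)C | starting material
3 | methyl 2-{[(2S)-1-tert-butoxy-3-methyl-1-oxobutan-2-yl]amino}cyclohex-1-ene-1-carboxylate | COC(=O)C1=C(N[C@@H](C(C)C)C(=O)OC(C)(C)C)CCCC1 | intermediate
4 | methyl (1R)-2-{[(2S)-1-tert-butoxy-3-methyl-1-oxobutan-2-yl]imino}-1-methylcyclohexane-1-carboxylate (not isolated) | CC(C)[C@@H](C(=O)OC(C)(C)C)N=C1CCCC[C@@]1(C)C(=O)OC | intermediate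
5 | methyl (1R)-1-methyl-2-oxocyclohexane-1-carboxylate | O=C1CCCC[C@@]1(C)C(=O)OC | intermediate
6 | methyl (1R,3RS)-1,3-dimethyl-2-oxocyclohexane-1-carboxylate | O=C1C(C)CCC[C@@]1(C)C(=O)OC | intermediate
7 | methyl (1R,3R)-3-(hydroxymethyl)-1,3-dimethyl-2-oxocyclohexane-1-carboxylate (not isolated) | O=C1[C@@](C)(CO)CCC[C@@]1(C)C(=O)OC | intermediate
8 | (1R,5R)-1,5-dimethyl-3-oxabicyclo[3.3.1]nonane-2,9-dione | O=C2[C@@](C)(CO1)CCC[C@@]2(C)C1=O | intermediate
9 | (1R,5S)-1,5-dimethyl-9-methylidene-3-oxabicyclo[3.3.1]nonan-2-one | C=C2[C@@](C)(CO1)CCC[C@@]2(C)C1=O | intermediate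
10 | (1R,5S,9R)-9-[(9-borabicyclo[3.3.1]nonan-9-yl)methyl]-1,5-dimethyl-3-oxabicyclo[3.3.1]nonan-2-one (not isolated) | B1(C[C@@H]3[C@@](C)(CO4)CCC[C@@]3(C)C4=O)C2CCCC1CCC2 | intermediate
11 | (1R,5S,9R)-9-(hydroxymethyl)-1,5-dimethyl-3-oxabicyclo[3.3.1]nonan-2-one | OC[C@@H]2[C@@](C)(CO1)CCC[C@@]2(C)C1=O | intermediate
12 | (1R,5S,9R)-9-(iodomethyl)-1,5-dimethyl-3-oxabicyclo[3.3.1]nonan-2-one | IC[C@@H]2[C@@](C)(CO1)CCC[C@@]2(C)C1=O | intermediate
13 | (1R,2RS,5S,9R)-9-(iodomethyl)-1,5-dimethyl-3-oxabicyclo[3.3.1]nonan-2-ol | IC[C@@H]2[C@@](C)(CO1)CCC[C@@]2(C)C1O | intermediate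
14 | methyl (triphenyl-λ5-phosphanylidene)acetate | COC(=O)C=P(c1ccccc1)(c1ccccc1)c1ccccc1 | starting material
15 | (1R,2R,3S)-3-(hydroxymethyl)-2-(iodomethyl)-1,3-dimethylcyclohexane-1-carbaldehyde (not isolated) | IC[C@@H]1[C@@](C)(CO)CCC[C@@]1(C)C=O | intermediate
16 | methyl (2E)-3-[(1S,2S,3S)-3-(hydroxymethyl)-2-(iodomethyl)-1,3-dimethylcyclohexyl]prop-2-enoate | IC[C@@H]1[C@@](C)(CO)CCC[C@@]1(C)/C=C/C(=O)OC | intermediate
17 | methyl (2E)-3-[(1S,2S,3S)-3-({[tert-butyl(dimethyl)silyl]oxy}methyl)-2-(iodomethyl)-1,3-dimethylcyclohexyl]prop-2-enoate | IC[C@@H]1[C@@](C)(CO[Si](C)(C)C(C)(C)C)CCC[C@@]1(C)/C=C/C(=O)OC | intermediate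
18 | methyl vinyl sulfone (methanesulfonylethene) | CS(=O)(=O)C=C | starting material
19 | primary C6 radical (17 with iodine replaced by an unpaired electron; not isolated) | [CH2][C@@H]1[C@@](C)(CO[Si](C)(C)C(C)(C)C)CCC[C@@]1(C)/C=C/C(=O)OC | intermediate
20 | α-sulfonyl C8 radical (adduct of 19 to the CH2 terminus of 18; not isolated) | CS(=O)(=O)[CH]CC[C@@H]1[C@@](C)(CO[Si](C)(C)C(C)(C)C)CCC[C@@]1(C)/C=C/C(=O)OC | intermediate
21 | α-ester C11 radical (20 after 6-exo closure of C8 onto C9; not isolated) | CS(=O)(=O)C1CC[C@@H]2[C@@](C)(CO[Si](C)(C)C(C)(C)C)CCC[C@@]2(C)[C@@H]1[CH]C(=O)OC | intermediate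
22 | methyl 2-[(1S,2RS,4aS,5S,8aR)-5-({[tert-butyl(dimethyl)silyl]oxy}methyl)-2-methanesulfonyl-5,8a-dimethyldecahydronaphthalen-1-yl]acetate | CS(=O)(=O)C1CC[C@@H]2[C@@](C)(CO[Si](C)(C)C(C)(C)C)CCC[C@@]2(C)[C@@H]1CC(=O)OC | intermediate
23 | 2-[(1S,2RS,4aS,5S,8aR)-5-({[tert-butyl(dimethyl)silyl]oxy}methyl)-2-methanesulfonyl-5,8a-dimethyldecahydronaphthalen-1-yl]ethan-1-ol | CS(=O)(=O)C1CC[C@@H]2[C@@](C)(CO[Si](C)(C)C(C)(C)C)CCC[C@@]2(C)[C@@H]1CCO | intermediate
24 | 2-[(1S,2RS,4aS,5S,8aR)-2-(bromomethanesulfonyl)-5-({[tert-butyl(dimethyl)silyl]oxy}methyl)-5,8a-dimethyldecahydronaphthalen-1-yl]ethan-1-ol (not isolated) | BrCS(=O)(=O)C1CC[C@@H]2[C@@](C)(CO[Si](C)(C)C(C)(C)C)CCC[C@@]2(C)[C@@H]1CCO | intermediate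
25 | episulfone: thiirane 1,1-dioxide spiro-fused at C8 (decalin C2) of 23 (not isolated) | O=S1(=O)CC12CC[C@@H]3[C@@](C)(CO[Si](C)(C)C(C)(C)C)CCC[C@@]3(C)[C@@H]2CCO | intermediate
26 | 2-[(1R,4aS,5S,8aS)-5-({[tert-butyl(dimethyl)silyl]oxy}methyl)-5,8a-dimethyl-2-methylidenedecahydronaphthalen-1-yl]ethan-1-ol | C=C1CC[C@@H]2[C@@](C)(CO[Si](C)(C)C(C)(C)C)CCC[C@@]2(C)[C@@H]1CCO | intermediate
27 | (1R,4aS,5S,8aS)-1-(2-bromoethyl)-5-({[tert-butyl(dimethyl)silyl]oxy}methyl)-5,8a-dimethyl-2-methylidenedecahydronaphthalene | C=C1CC[C@@H]2[C@@](C)(CO[Si](C)(C)C(C)(C)C)CCC[C@@]2(C)[C@@H]1CCBr | intermediate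
28 | (S)-β-butyrolactone ((4S)-4-methyloxetan-2-one) | C[C@H]1CC(=O)O1 | starting material
29 | {2-[(1R,4aS,5S,8aS)-5-({[tert-butyl(dimethyl)silyl]oxy}methyl)-5,8a-dimethyl-2-methylidenedecahydronaphthalen-1-yl]ethyl}magnesium bromide (not isolated) | C=C1CC[C@@H]2[C@@](C)(CO[Si](C)(C)C(C)(C)C)CCC[C@@]2(C)[C@@H]1CC[Mg]Br | intermediate
30 | (3S)-5-[(1R,4aS,5S,8aS)-5-({[tert-butyl(dimethyl)silyl]oxy}methyl)-5,8a-dimethyl-2-methylidenedecahydronaphthalen-1-yl]-3-methylpentanoic acid | C=C1CC[C@@H]2[C@@](C)(CO[Si](C)(C)C(C)(C)C)CCC[C@@]2(C)[C@@H]1CC[C@H](C)CC(=O)O | intermediate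
31 | prop-2-en-1-yl (3S)-5-[(1R,4aS,5S,8aS)-5-({[tert-butyl(dimethyl)silyl]oxy}methyl)-5,8a-dimethyl-2-methylidenedecahydronaphthalen-1-yl]-3-methylpentanoate | C=C1CC[C@@H]2[C@@](C)(CO[Si](C)(C)C(C)(C)C)CCC[C@@]2(C)[C@@H]1CC[C@H](C)CC(=O)OCC=C | intermediate
32 | prop-2-en-1-yl (3S)-5-[(1R,4aS,5S,8aS)-5-(hydroxymethyl)-5,8a-dimethyl-2-methylidenedecahydronaphthalen-1-yl]-3-methylpentanoate | C=C1CC[C@@H]2[C@@](C)(CO)CCC[C@@]2(C)[C@@H]1CC[C@H](C)CC(=O)OCC=C | intermediate
33 | (2E)-3-[4-(acetyloxy)phenyl]prop-2-enoic acid | CC(=O)Oc1ccc(/C=C/C(=O)O)cc1 | starting material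
34 | (2E)-3-[4-(acetyloxy)phenyl]prop-2-enoyl chloride (not isolated) | CC(=O)Oc1ccc(/C=C/C(=O)Cl)cc1 | intermediate
35 | prop-2-en-1-yl (3S)-5-[(1R,4aS,5S,8aS)-5-({[(2E)-3-(4-acetoxyphenyl)prop-2-enoyl]oxy}methyl)-5,8a-dimethyl-2-methylidenedecahydronaphthalen-1-yl]-3-methylpentanoate | C=C1CC[C@@H]2[C@@](C)(COC(=O)/C=C/c3ccc(OC(C)=O)cc3)CCC[C@@]2(C)[C@@H]1CC[C@H](C)CC(=O)OCC=C | intermediate
36 | (3S)-5-[(1R,4aS,5S,8aS)-5-({[(2E)-3-(4-hydroxyphenyl)prop-2-enoyl]oxy}methyl)-5,8a-dimethyl-2-methylidenedecahydronaphthalen-1-yl]-3-methylpentanoic acid | C=C1CC[C@@H]2[C@@](C)(COC(=O)/C=C/c3ccc(O)cc3)CCC[C@@]2(C)[C@@H]1CC[C@H](C)CC(=O)O | target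

**Total step count:** 19. **Longest linear sequence:** 19 steps (1 → 36).

**Steps most likely to fail**

Step 11. What may go wrong: hydrogen transfer to the C8 radical before ring closure, chain growth with a second vinyl sulfone, or poor facial control at C9 in the radical closure. Fallback (sets out from 17, comes back at 22): the two bonds are made in separate radical and carbanionic events. Compound 17 and 18 are treated with Bu3SnH (added in one portion) and AIBN in benzene at 80 °C, so that reduction outruns cyclisation and the open-chain Giese adduct methyl (2E)-3-[(1S,2S,3S)-3-({[tert-butyl(dimethyl)silyl]oxy}methyl)-2-[3-(methanesulfonyl)propyl]-1,3-dimethylcyclohexyl]prop-2-enoate F1 is obtained. Treatment of it with LiN(i-Pr)2 in THF (−78 → 0 °C) should generate the α-sulfonyl carbanion at C8, which closes ring B by intramolecular 6-exo Michael addition to the enoate and gives 22 after protonation.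

Step 13. What may go wrong: double halogenation of the S-methyl group and other base-driven side reactions, so that halo-alkenes or sulfonic acids form instead of clean SO2 extrusion. Fallback (sets out from 17, comes back at 26): the methylene carbon is brought in by sulfone alkylation and not from the S-methyl group. The annulation of step 11 is run with phenyl vinyl sulfone in place of 18 to give methyl 2-[(1S,2RS,4aS,5S,8aR)-2-(benzenesulfonyl)-5-({[tert-butyl(dimethyl)silyl]oxy}methyl)-5,8a-dimethyldecahydronaphthalen-1-yl]acetate F2. LiAlH4 reduction gives 2-[(1S,2RS,4aS,5S,8aR)-2-(benzenesulfonyl)-5-({[tert-butyl(dimethyl)silyl]oxy}methyl)-5,8a-dimethyldecahydronaphthalen-1-yl]ethan-1-ol F3. Double deprotonation with n-BuLi (2.2 equiv, THF, −78 → 0 °C) and alkylation of the C8 carbanion with Bu3SnCH2I gives the β-stannyl sulfone 2-{(1S,2RS,4aS,5S,8aR)-2-(benzenesulfonyl)-5-({[tert-butyl(dimethyl)silyl]oxy}methyl)-5,8a-dimethyl-2-[(tributylstannyl)methyl]decahydronaphthalen-1-yl}ethan-1-ol F4, which should lose tributyltin benzenesulfinate on warming (brief Bu4NF treatment, short enough to spare the silyl ether, if needed) to give 26.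

Step 4. What may go wrong: the methoxide released on lactonisation attacks the non-enolisable β-keto ester or lactone (retro-Claisen ring cleavage), or the retro-aldol equilibration is too slow to funnel the trans aldolate. Fallback (sets out from 6, comes back at 8): an irreversible alkylation followed by acid-mediated lactonisation. The enolate of 6 (LiN(i-Pr)2, THF, −78 °C) is alkylated with benzyl chloromethyl ether to give methyl (1R,3RS)-3-[(benzyloxy)methyl]-1,3-dimethyl-2-oxocyclohexane-1-carboxylate F5 as a mixture of C3 epimers. Hydrogenolysis (H2, Pd on carbon, EtOAc) frees the alcohols, and TsOH (cat.) in toluene at reflux closes only the cis-hydroxy ester 7 to 8 with loss of methanol; the trans-hydroxy ester cannot lactonise and is separated.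

**Further compounds**
F1 | step 11 | methyl (2E)-3-[(1S,2S,3S)-3-({[tert-butyl(dimethyl)silyl]oxy}methyl)-2-[3-(methanesulfonyl)propyl]-1,3-dimethylcyclohexyl]prop-2-enoate | CS(=O)(=O)CCC[C@@H]1[C@@](C)(CO[Si](C)(C)C(C)(C)C)CCC[C@@]1(C)/C=C/C(=O)OC
F2 | step 13 | methyl 2-[(1S,2RS,4aS,5S,8aR)-2-(benzenesulfonyl)-5-({[tert-butyl(dimethyl)silyl]oxy}methyl)-5,8a-dimethyldecahydronaphthalen-1-yl]acetate | O=S(=O)(c1ccccc1)C1CC[C@@H]2[C@@](C)(CO[Si](C)(C)C(C)(C)C)CCC[C@@]2(C)[C@@H]1CC(=O)OC
F3 | step 13 | 2-[(1S,2RS,4aS,5S,8aR)-2-(benzenesulfonyl)-5-({[tert-butyl(dimethyl)silyl]oxy}methyl)-5,8a-dimethyldecahydronaphthalen-1-yl]ethan-1-ol | O=S(=O)(c1ccccc1)C1CC[C@@H]2[C@@](C)(CO[Si](C)(C)C(C)(C)C)CCC[C@@]2(C)[C@@H]1CCO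
F4 | step 13 | 2-{(1S,2RS,4aS,5S,8aR)-2-(benzenesulfonyl)-5-({[tert-butyl(dimethyl)silyl]oxy}methyl)-5,8a-dimethyl-2-[(tributylstannyl)methyl]decahydronaphthalen-1-yl}ethan-1-ol | CCCC[Sn](CCCC)(CCCC)CC1(S(=O)(=O)c2ccccc2)CC[C@@H]2[C@@](C)(CO[Si](C)(C)C(C)(C)C)CCC[C@@]2(C)[C@@H]1CCO
F5 | step 4 | methyl (1R,3RS)-3-[(benzyloxy)methyl]-1,3-dimethyl-2-oxocyclohexane-1-carboxylate | O=C1C(C)(COCc2ccccc2)CCC[C@@]1(C)C(=O)OC
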